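A closed, stirred vessel holds solid substrate that passes into solution as starting material, which closes to ring or pairs to open dimer.

| flask | solid substrate | remark | time |
|---|---|---|---|
| autumn | 0.25 M | the very flask that is asked about, followed so far |  |
| dusk | 0.50 M | run made earlier |  |
| flask | 0.25 M |  | 40 min |

| run | time / min | ring / % | solid substrate / % |
|---|---|---|---|
| autumn | 0.667 | 0 | 98.3 |
| autumn | 1.33 | 0 | 97.9 |
| autumn | 3.00 | 0.4 | 96.2 |
| autumn | 8.00 | 0.9 | 89.8 |
| dusk | 8.00 | 0.4 | 94.6 |
| dusk | 15.0 | 1.1 | 91.1 |
| dusk | 20.0 | 2.4 | 87.8 |
| dusk | 30.0 | 5.4 | 82.5 |

(readings scatter by 0.3 percentage points)

- percentages count the solid substrate that a species holds: one open dimer counts as two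
- solid, in amounts per volume of the solution: solid substrate
- candidate steps: 2 starting material <-> open dimer; solid substrate <-> starting material; starting material -> ring
- at the start none of the solid substrate is in solution

1. how much ring there is at 40 min, in percent of the solid substrate charged
2. the change that raises the amount of ring at 40 min, in percent of the solid substrate charged most ("none" if none brings more than 2 percentage points) (west / north-east / none)
3. amount of ring at 40 min, in percent of the solid substrate charged, after west

- west: doubling the solubility of the solid substrate, all else as stated
- north-east: doubling the dissolution coefficient of the solid substrate, all else as stated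

1. In the autumn run 0.00319 M min⁻¹ leaves the solid over the first 8.00 min, and in the dusk run, with 0.50 M charged, 0.00338 M min⁻¹ over the same time; this feed, the molar loss of solid per minute, is frozen as a pseudo-zero-order supply, so c(ring) in molar terms carries over from the dusk run to the autumn flask.

2. The frozen feed takes 51.0% of the autumn charge from the solid by 40 min, a crude ceiling, and it overcounts, because the dusk run's feed sinks to 0.00265 M min⁻¹ between its last readings.

3. A frozen feed makes c(starting material) grow with time and c(ring) with its square, so scaling the dusk run's 0.0270 M at 30.0 min gives a ceiling of 19.2% for the autumn flask.

4. The dusk run makes ring at 0.00143 M min⁻¹, below the late feed, so the dissolved pool is still filling, and continuing that rate gives a floor of 16.5%.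

5. West doubles the feed and the level the pool heads for, north-east the feed at the old level, so west is my pick, with ring below 38.4%.

6. The forecast, 17%, stands inside the bracket; it picks west with 32%: “Doubling solubility doubles the dissolved pool and so the ring”.

7. The flask gives 16.7%, and west gains 15 percentage points against 12 points for north-east, reaching 32.2%.

    2 starting material ⇌ open dimer (K = 1.50 L mol⁻¹, k = 0.0870 L mol⁻¹ min⁻¹)
    solid substrate ⇌ starting material, rate k2*(cs2 - [starting material]) while solid is left; crystals form when [starting material] > cs2 (solubility = 0.240 M, k = 0.0140 min⁻¹)
    starting material → ring (k = 0.0260 min⁻¹)

In the autumn flask starting material is made 2.10 times as fast as it is used at 18.5 min and 1.31 times at 40.0 min, so at the asked time its pool, 25.1% of the charge, is still filling while 55.3% stands as solid. The frozen feed 0.00319 M min⁻¹ counts 51.0% gone from the solid by then, and 44.7% has gone. In the same flask read at 60.0 min, that feed counts 76.5%, against 64.1% gone and ring at 30.8%.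

The data stem from a simulated flask with made-up constants, noise included.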